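Take the logarithm of the target readings and compare flasks in powers of ten, because a ratio between two flasks read at nearly the same time can be judged without knowing the level of either. In each flask starting material is fed over 2.0 h into a stirred solution of partner and protic impurity, and the flasks differ in the impurity charge.

| flask | starting material | partner | protic impurity | remark | time |
|---|---|---|---|---|---|
| ash | 0.30 M (fed, over 2.0 h) | 1.5 equiv | 0.034 M | run made earlier; the fed solution adds 0.10 times the starting volume |  |
| larch | 0.30 M (fed, over 2.0 h) | 1.5 equiv | 0.087 M | run made earlier; the fed solution adds 0.10 times the starting volume |  |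
| birch | 0.30 M (fed, over 2.0 h) | 1.5 equiv | 0.19 M | run made earlier; the fed solution adds 0.10 times the starting volume |  |
| south-east | 0.30 M (fed, over 2.0 h) | 1.50 equiv | 0.0300 M | the fed solution adds 0.10 times the starting volume | 15 d |
| north-east | 0.30 M (fed, over 2.0 h) | 1.50 equiv | 0.100 M | the fed solution adds 0.10 times the starting volume | 15 d |
| east | 0.30 M (fed, over 2.0 h) | 1.50 equiv | 0.250 M | the fed solution adds 0.10 times the starting volume | 15 d |

- ash (time / d: target / %): 1.04: 12; 2.50: 18; 5.00: 22; 8.00: 20; 10.0: 23
- larch (time / d: target / %): 0.833: 9; 1.67: 15; 3.00: 21; 6.00: 19; 10.0: 17
- birch (time / d: target / %): 0.833: 5; 1.67: 13; 3.00: 15; 6.00: 15; 10.0: 16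

(standard deviation of a reading: 1.5 percentage points)

1. amount of target at the end, in percent of the starting material charged for south-east, north-east, east, in this order
2. how the row runs (falls, then rises / rises all the way / hardly changes / falls all the way / rises, then falls)

- charges are per starting volume, the dose included; the dosed solution carries all of it
- "hardly changes" means that all values lie within two and a half points (for a concentration: within two and a half percent of the largest)

The quantity to carry is the impurity penalty, a semi-log slope: the decades of target lost per molar of protic impurity, with the other charges held as in these runs. It can be reached in two ways from separate readings. The middle readings set ash, 22% at 5.00 d, against birch, 15% at 6.00 d, and give 1.07 M⁻¹. The last readings, 23% and 16% at 10.0 d, give 1.01 M⁻¹. The scatter of the readings puts about 0.337 M⁻¹ on either value, and the two differ by less than that, so their mean is trusted as the impurity penalty, 1.04 M⁻¹.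

My own reckoning therefore commits to ratios. East should hold 0.591 of the target in south-east, north-east should hold 0.846 of it, and the row should fall throughout. The level stays open: larch reads 21% at 3.00 d and 17% at 10.0 d, a step larger than the scatter, ash reads 22% at 5.00 d and 23% at 10.0 d, and the asked time of 15 d lies beyond every reading. The ratios assume that any later drift takes the same fraction from each flask.

The forecast gives 22%, 18.3% and 13.3%, a row that falls all the way, on the ground that “The plateau falls steadily as impurity rises”. The flasks give 16.9%, 15.0% and 11.5%, and the row falls all the way.

    partner → second intermediate (k = 1.30 × 10⁻⁴ s⁻¹)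
    open intermediate + second intermediate ⇌ target (K = 1.20 M⁻¹, k = 1.10 × 10⁻⁴ M⁻¹ s⁻¹)
    starting material + protic impurity → quenched substrate (k = 4.20 × 10⁻⁵ M⁻¹ s⁻¹)
    2 open intermediate → homo product (k = 2.50 × 10⁻⁶ M⁻¹ s⁻¹)
    starting material → open intermediate (k = 6.60 × 10⁻⁶ s⁻¹)

Applied to the south-east value, the impurity penalty gives 14.3% for north-east and 9.99% for east, against 15.0% and 11.5%, so east holds a larger fraction of the south-east target than reckoned. The largest single effect on the fall along the row is the loss of starting material with protic impurity to quenched substrate: in the run without that step, the change from south-east to east goes from −5.4 percentage points to 0 points.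

The earlier runs and the new flask are calculated for substances that don't exist; noise was put on by code.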